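The data are simulated with made-up constants; the scatter is artificial.

Time is my ruler here: I count every flask in substrate lifetimes.

| flask | substrate | first nucleophile | second nucleophile | remark | time |
|---|---|---|---|---|---|
| summer | 0.010 M | 0.95 equiv | 5 equiv | run made earlier |  |
| dusk | 0.010 M | 0.95 equiv | 2.5 equiv | run made earlier |  |
| autumn | 0.010 M | 0.95 equiv | 10 equiv | run made earlier |  |
| winter | 0.020 M | 0.95 equiv | 5 equiv | run made earlier |  |
| beta | 0.010 M | 0.950 equiv (fed, over 15 d) | 5.00 equiv | all else is in the flask from the start; the feed brings no volume worth counting | 20 d |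
| gamma | 0.010 M | 0.950 equiv (in portions, 5, over 15 d) | 5.00 equiv | first portion at the start, last at 15 d | 20 d |
| delta | 0.010 M | 0.950 equiv | 5.00 equiv | everything together at the start | 20 d |
| eta | 0.010 M (fed, over 15 d) | 0.950 equiv | 5.00 equiv | all else is in the flask from the start; the feed brings no volume worth counting | 20 d |

| run | time / d | target / % | other capture product / % | substrate / % |
|---|---|---|---|---|
| summer | 1.04 | 17.3 | 14.1 | 67.4 |
| summer | 1.67 | 25.6 | 21.8 | 53.9 |
| summer | 2.00 | 25.9 | 25.9 | 44.9 |
| summer | 3.00 | 33.1 | 34.4 | 32.8 |
| summer | 5.00 | 42.0 | 42.8 | 15.5 |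
| summer | 8.00 | 48.2 | 47.5 | 3.5 |
| summer | 12.0 | 50.1 | 49.7 | 0.6 |
| dusk | 0.625 | 15.0 | 5.2 | 80.9 |
| dusk | 1.67 | 32.2 | 13.6 | 51.9 |
| dusk | 3.00 | 45.5 | 22.8 | 32.6 |
| dusk | 5.00 | 55.8 | 32.9 | 15.4 |
| dusk | 8.00 | 59.1 | 35.3 | 4.8 |
| dusk | 10.0 | 61.7 | 34.5 | 1.4 |
| dusk | 12.0 | 61.9 | 35.7 | 0.2 |
| autumn | 1.67 | 17.9 | 27.9 | 51.7 |
| autumn | 3.00 | 24.7 | 44.8 | 30.8 |
| autumn | 5.00 | 30.2 | 54.4 | 13.1 |
| autumn | 6.00 | 31.6 | 59.0 | 10.8 |
| autumn | 8.00 | 34.5 | 61.3 | 3.9 |
| autumn | 10.0 | 33.7 | 64.8 | 2.7 |
| autumn | 12.0 | 35.7 | 62.7 | 0.5 |
| winter | 1.04 | 18.2 | 15.1 | 66.1 |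
| winter | 3.00 | 34.3 | 32.8 | 32.1 |
| winter | 6.00 | 43.2 | 44.9 | 9.0 |
| winter | 8.00 | 46.7 | 49.1 | 3.9 |
| winter | 12.0 | 49.2 | 49.6 | 2.3 |

(readings scatter by 1 percentage point)

- the best flask by share of target in target plus other capture product; "all alike" if 1.5 percentage points covers them all (beta / gamma / delta / eta / all alike)
- share of target in target plus other capture product at the end, beta
- share of target in target plus other capture product at the end, gamma
- share of target in target plus other capture product at the end, delta
- share of target in target plus other capture product at the end, eta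



At 5.00 d, summer reads 15.5% of its substrate left, dusk 15.4% and autumn 13.1%, though the second nucleophile goes from 2.5 equiv to 10 equiv. Winter, at twice the concentration, reads 32.1% at 3.00 d against 32.8% in summer. So the loss reads as first order, with a rate-limiting step that shows no response, within the scatter, to the second nucleophile or to the concentration. From summer I take the substrate lifetime, the mean time a molecule stays substrate: 2.68 d.

Now I draw the substrate curve of eta. It starts from zero with a slope of 0.0667 /d, as a fraction of the charge. Loss grows with the amount, so the rise bends at a knee near one lifetime and runs into the level where loss equals feed, lifetime over feed time: 17.9% of the charge. The feed lasts 5.59 lifetimes, so eta stands on that level when the feed stops. A second knee follows, and the curve falls for 1.86 lifetimes to about 2.77% at 20 d. Delta's substrate falls from the whole charge on the same lifetime and crosses eta's curve at 5.06 d. On my reckoning, substrate leaves eta on average at 10.2 d, later than delta at 2.68 d. The earlier runs hold no reading of either nucleophile, so I commit to this curve and to no share.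

The forecast gives 15% for beta, 19.3% for gamma, 50% for delta and 50.2% for eta, and names eta best, holding that “feeding substrate leaves the capture competition unchanged”.

The flasks give 18.7% for beta, 21.8% for gamma, 50.5% for delta and 68.4% for eta, which stands 18 percentage points above the forecast.

    substrate → intermediate (k = 0.0158 /h)
    first nucleophile + intermediate → target (k = 2230 /M/h)
    second nucleophile + intermediate → other capture product (k = 257 /M/h)
    first nucleophile ⇌ dormant form (K = 1.23, k = 0.0228 /h)
    second nucleophile → decomposed reagent (k = 0.00636 /h)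

In delta, the second nucleophile's half-life by decomposition alone is 4.5 d. Counted on that clock, the mean passing of substrate stands at 0.596 half-lives in delta and at 2.24 in eta. In beta, where the substrate is present from the start, 5.59 lifetimes reckon to 0.374% left, and the flask holds 0.339% at 15.0 d.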